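**Retrosynthetic overview**

Numbering used below: ring C1 (C=O), C2=C3(CH3), C4 (CHOH), C5 (CH bearing the chain), C6 (CH2); chain C1'–C16'. The target 16 is the cis-(4S,5S) isomer, and the last disconnection is hydrolysis of a C1 dioxolane (15).
Key disconnection: ring bond C4–C5, made by a nickel-catalysed, enantioselective reductive aldehyde–1,3-diene cyclisation (intramolecular homoallylation) of the achiral (Z)-enal/(E,E)-diene 14. This step closes the only carbocycle and sets C4 and C5 together.
Enabling feature: the bishomoallylic alcohol array O–C4–C5–C1'H2–C2'=C3' (ring carbinol C4, ring CH C5, first CH2 and first trisubstituted alkene of the chain). It is the retron of a 1,2-hydro-hydroxyalkylation of a C5=C1'–C2'=C3' diene, and the cis C2=C3 bond of the six-membered ring holds aldehyde and diene together.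
Enal 14 comes from the (Z)-enoate 12 (Still–Gennari on α-ketal aldehyde 11). The diene arises by E-selective Wittig union of the geranylgeranyl tributylphosphonium ylide (from geranylgeraniol 6) with lactol 5, made from ethyl 4-(benzyloxy)-3-oxobutanoate 1.
Order of rings: the temporary dioxolane (step 1) and a temporary lactone/lactol (steps 2–3, opened in step 6) come first; the cyclohexene ring is formed last, in step 11.

Key step: step 11

Assumption: the sense of induction of the spiro phosphoramidite in step 11 cannot be derived with certainty from intermolecular precedent; the ligand enantiomer used is the one leading to the (8S,9S) series.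

**Route**

Step 1
Reactants: 1 ethyl 4-(benzyloxy)-3-oxobutanoate
Product: 2 ethyl 2-{2-[(benzyloxy)methyl]-1,3-dioxolan-2-yl}acetate
Conditions: ethylene glycol (3 equiv), p-TsOH·H2O (5 mol %), benzene, reflux, Dean–Stark
Reagents that add atoms: ethylene glycol, OCCO
Why: Acid-catalysed ketalisation of the ketone of a β-keto ester with azeotropic removal of water is routine and masks C1 for the whole route; no stereocentre is formed.

Step 2
Reactants: 2 ethyl 2-{2-[(benzyloxy)methyl]-1,3-dioxolan-2-yl}acetate
Product: 4 1,4,7-trioxaspiro[4.4]nonan-8-one, via hydroxy ester 3 (not isolated)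
Conditions: H2 (1 atm), 10% Pd/C, EtOAc, rt; filter; toluene, 80 °C
Reagents that add atoms: none
Why: Hydrogenolysis of the benzyl ether frees the primary alcohol, which lactonises onto the ester (five-membered ring, favoured by the quaternary ketal carbon) under neutral conditions that avoid β-elimination of the ketal oxygen.

Step 3
Reactants: 4 1,4,7-trioxaspiro[4.4]nonan-8-one
Product: 5 1,4,7-trioxaspiro[4.4]nonan-8-ol (lactol, both epimers)
Conditions: iBu2AlH (1.1 equiv), CH2Cl2, −78 °C; aq. potassium sodium tartrate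
Reagents that add atoms: none
Why: Half-reduction of a γ-lactone with iBu2AlH at −78 °C stops at the lactol because the aluminium hemiacetal is stable until work-up; the lactol carbon is the future C5.

Step 4
Reactants: 6 (2E,6E,10E)-geranylgeraniol
Product: 7 (2E,6E,10E)-geranylgeranyl bromide
Conditions: PBr3 (0.4 equiv), Et2O, 0 °C
Reagents that add atoms: phosphorus tribromide, BrP(Br)Br
Why: Bromination of a primary allylic alcohol with PBr3 at 0 °C is an SN2 process that leaves the 2E double bond in place.

Step 5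
Reactants: 7 (2E,6E,10E)-geranylgeranyl bromide
Product: 8 tributyl[(2E,6E,10E)-geranylgeranyl]phosphonium bromide
Conditions: PBu3 (1.05 equiv), MeCN, rt
Reagents that add atoms: tributylphosphine, CCCCP(CCCC)CCCC
Why: SN2 quaternisation of tributylphosphine by the allylic bromide gives the salt needed for an E-selective allylic Wittig reaction.

Step 6
Reactants: 8 tributyl[(2E,6E,10E)-geranylgeranyl]phosphonium bromide; 5 1,4,7-trioxaspiro[4.4]nonan-8-ol
Product: 10 {2-[(2E,4E,8E,12E)-5,9,13,17-tetramethyloctadeca-2,4,8,12,16-pentaen-1-yl]-1,3-dioxolan-2-yl}methanol, via ylide 9 (not isolated)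
Conditions: 8 (2.2 equiv), KOt-Bu (2.2 equiv), THF, −78 °C; then 5, −78 °C → rt
Reagents that add atoms: none
Why: Wittig olefination of the lactol through its open hydroxy-aldehyde form makes C5=C1' and frees the C2 hydroxyl; allylic trialkylphosphonium ylides are known to give mainly E-alkenes, the second equivalent of ylide serves as base for the lactol OH, and the E-C2'=C3' bond is carried over from 6.

Step 7
Reactants: 10 {2-[(2E,4E,8E,12E)-5,9,13,17-tetramethyloctadeca-2,4,8,12,16-pentaen-1-yl]-1,3-dioxolan-2-yl}methanol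
Product: 11 2-[(2E,4E,8E,12E)-5,9,13,17-tetramethyloctadeca-2,4,8,12,16-pentaen-1-yl]-1,3-dioxolane-2-carbaldehyde
Conditions: Dess–Martin periodinane (1.3 equiv), NaHCO3, CH2Cl2, 0 °C → rt
Reagents that add atoms: none
Why: Dess–Martin oxidation of a neopentyl-type primary alcohol to the aldehyde is mild and buffered and should leave the ketal, the diene and the isolated alkenes untouched.

Step 8
Reactants: 11 2-[(2E,4E,8E,12E)-5,9,13,17-tetramethyloctadeca-2,4,8,12,16-pentaen-1-yl]-1,3-dioxolane-2-carbaldehyde
Product: 12 ethyl (2Z)-2-methyl-3-{2-[(2E,4E,8E,12E)-5,9,13,17-tetramethyloctadeca-2,4,8,12,16-pentaen-1-yl]-1,3-dioxolan-2-yl}prop-2-enoate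
Conditions: ethyl 2-[bis(2,2,2-trifluoroethoxy)phosphoryl]propanoate (1.3 equiv), KN(SiMe3)2 (1.25 equiv), 18-crown-6 (3 equiv), THF, −78 °C
Reagents that add atoms: ethyl 2-[bis(2,2,2-trifluoroethoxy)phosphoryl]propanoate, CCOC(=O)C(C)P(=O)(OCC(F)(F)F)OCC(F)(F)F
Why: Still–Gennari olefination: the electron-poor bis(trifluoroethyl) phosphonate with a dissociated potassium counter-ion eliminates fast from the kinetically formed adduct and should give the Z-trisubstituted enoate, which places the future C4 cis to C1 across C2=C3 as the ring closure requires.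

Step 9
Reactants: 12 ethyl (2Z)-2-methyl-3-{2-[(2E,4E,8E,12E)-5,9,13,17-tetramethyloctadeca-2,4,8,12,16-pentaen-1-yl]-1,3-dioxolan-2-yl}prop-2-enoate
Product: 13 (2Z)-2-methyl-3-{2-[(2E,4E,8E,12E)-5,9,13,17-tetramethyloctadeca-2,4,8,12,16-pentaen-1-yl]-1,3-dioxolan-2-yl}prop-2-en-1-ol
Conditions: iBu2AlH (2.5 equiv), CH2Cl2, −78 °C; aq. potassium sodium tartrate; Et3N-deactivated silica
Reagents that add atoms: none
Why: iBu2AlH reduces the enoate 1,2 to the allylic alcohol with retention of the Z geometry; work-up and chromatography are kept neutral or basic because the Z-hydroxy ketal can close to a furan under acid.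

Step 10
Reactants: 13 (2Z)-2-methyl-3-{2-[(2E,4E,8E,12E)-5,9,13,17-tetramethyloctadeca-2,4,8,12,16-pentaen-1-yl]-1,3-dioxolan-2-yl}prop-2-en-1-ol
Product: 14 (2Z)-2-methyl-3-{2-[(2E,4E,8E,12E)-5,9,13,17-tetramethyloctadeca-2,4,8,12,16-pentaen-1-yl]-1,3-dioxolan-2-yl}prop-2-enal
Conditions: activated MnO2 (20 equiv), CH2Cl2, rt; filtration; used at once
Reagents that add atoms: none
Why: MnO2 oxidises allylic alcohols selectively under neutral heterogeneous conditions and is removed by filtration, which should limit Z to E isomerisation of the enal.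

Step 11
Reactants: 14 (2Z)-2-methyl-3-{2-[(2E,4E,8E,12E)-5,9,13,17-tetramethyloctadeca-2,4,8,12,16-pentaen-1-yl]-1,3-dioxolan-2-yl}prop-2-enal
Product: 15 (8S,9S)-7-methyl-9-[(2E,6E,10E)-3,7,11,15-tetramethylhexadeca-2,6,10,14-tetraen-1-yl]-1,4-dioxaspiro[4.5]dec-6-en-8-ol
Conditions: Ni(cod)2 (10 mol %), SIPHOS [N,N-dimethyl-O,O'-(1,1'-spirobiindane-7,7'-diyl)phosphoramidite] (20 mol %, enantiomer chosen for the configuration of 15), Et3B (3 equiv), THF, 0 °C → rt; aq. NaHCO3
Reagents that add atoms: none
Why: Zerovalent nickel binds the C5=C1'–C2'=C3' diene and the Et3B-activated aldehyde and couples them oxidatively at C4–C5 to an oxanickelacycle whose allyl part spans C1'–C3'; ethyl transfer from boron, β-hydride elimination (loss of ethylene) and C–H reductive elimination at the less hindered allyl terminus C1' give the boron alkoxide of 15, hydrolysed on work-up. The closest known reaction type is the nickel-catalysed homoallylation of aldehydes with 1,3-dienes promoted by Et3B or Et2Zn, which is known for ω-dienyl aldehydes (five- and six-membered rings) and in enantioselective form with chiral monodentate phosphorus ligands. The cyclohexene ring closes in a 6-exo mode with respect to the diene (the tethered diene terminus C5 is attacked and the rest of the diene stays outside the ring), helped by the Z-C2=C3 bond and the quaternary ketal carbon C1, which hold C4 and C5 close. C4 and C5 are formed together: O and C1' are both bound to nickel in the bond-forming step, which in the half-chair is reached with a small O–C4–C5–C1' dihedral only in the cis-fused arrangement, so OH and the chain should come out cis, and the chiral ligand selects the pair of enantiotopic faces that gives (8S,9S). The step needs 1,2-addition to the enal, reaction at the conjugated diene only, and hydrogen delivery to C1' with the E-C2'=C3' bond kept; the α-methyl, β-quaternary enal is a poor conjugate acceptor, nickel does not engage the isolated trisubstituted alkenes, and a σ-allyl at tertiary C3' (needed for the wrong regiochemistry or for E/Z scrambling) is disfavoured. The geometry of the C5=C1' bond is lost because C1' ends as CH2.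

Step 12
Reactants: 15 (8S,9S)-7-methyl-9-[(2E,6E,10E)-3,7,11,15-tetramethylhexadeca-2,6,10,14-tetraen-1-yl]-1,4-dioxaspiro[4.5]dec-6-en-8-ol
Product: 16 (4S,5S)-4-hydroxy-3-methyl-5-[(2E,6E,10E)-3,7,11,15-tetramethylhexadeca-2,6,10,14-tetraen-1-yl]cyclohex-2-en-1-one
Conditions: PPTS (0.2 equiv), acetone–H2O (10:1), rt
Reagents that add atoms: water, O
Why: Mild acid hydrolysis of the allylic ketal through a stabilised allylic oxocarbenium ion should give the conjugated enone directly without touching C4, C5 or the polyene, so the configuration set in step 11 is kept.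

**Compound list**

1 | ethyl 4-(benzyloxy)-3-oxobutanoate | CCOC(=O)CC(=O)COCc1ccccc1 | starting material
2 | ethyl 2-{2-[(benzyloxy)methyl]-1,3-dioxolan-2-yl}acetate | CCOC(=O)CC1(COCc2ccccc2)OCCO1 | intermediate
3 | ethyl 2-[2-(hydroxymethyl)-1,3-dioxolan-2-yl]acetate (not isolated) | CCOC(=O)CC1(CO)OCCO1 | intermediate
4 | 1,4,7-trioxaspiro[4.4]nonan-8-one | O=C1CC2(CO1)OCCO2 | intermediate
5 | 1,4,7-trioxaspiro[4.4]nonan-8-ol (both epimers at the hemiacetal carbon) | OC1CC2(CO1)OCCO2 | intermediate
6 | (2E,6E,10E)-3,7,11,15-tetramethylhexadeca-2,6,10,14-tetraen-1-ol (geranylgeraniol) | CC(C)=CCC/C(C)=C/CC/C(C)=C/CC/C(C)=C/CO | starting material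
7 | (2E,6E,10E)-1-bromo-3,7,11,15-tetramethylhexadeca-2,6,10,14-tetraene | CC(C)=CCC/C(C)=C/CC/C(C)=C/CC/C(C)=C/CBr | intermediate
8 | tributyl[(2E,6E,10E)-3,7,11,15-tetramethylhexadeca-2,6,10,14-tetraen-1-yl]phosphonium bromide | CC(C)=CCC/C(C)=C/CC/C(C)=C/CC/C(C)=C/C[P+](CCCC)(CCCC)CCCC.[Br-] | intermediate
9 | tributyl[(2E,6E,10E)-3,7,11,15-tetramethylhexadeca-2,6,10,14-tetraen-1-ylidene]phosphorane (ylide, not isolated) | CC(C)=CCC/C(C)=C/CC/C(C)=C/CC/C(C)=C/C=P(CCCC)(CCCC)CCCC | intermediate
10 | {2-[(2E,4E,8E,12E)-5,9,13,17-tetramethyloctadeca-2,4,8,12,16-pentaen-1-yl]-1,3-dioxolan-2-yl}methanol | OCC1(C/C=C/C=C(C)/CC/C=C(C)/CC/C=C(C)/CCC=C(C)C)OCCO1 | intermediate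
11 | 2-[(2E,4E,8E,12E)-5,9,13,17-tetramethyloctadeca-2,4,8,12,16-pentaen-1-yl]-1,3-dioxolane-2-carbaldehyde | O=CC1(C/C=C/C=C(C)/CC/C=C(C)/CC/C=C(C)/CCC=C(C)C)OCCO1 | intermediate
12 | ethyl (2Z)-2-methyl-3-{2-[(2E,4E,8E,12E)-5,9,13,17-tetramethyloctadeca-2,4,8,12,16-pentaen-1-yl]-1,3-dioxolan-2-yl}prop-2-enoate | CCOC(=O)/C(C)=C\C1(C/C=C/C=C(C)/CC/C=C(C)/CC/C=C(C)/CCC=C(C)C)OCCO1 | intermediate
13 | (2Z)-2-methyl-3-{2-[(2E,4E,8E,12E)-5,9,13,17-tetramethyloctadeca-2,4,8,12,16-pentaen-1-yl]-1,3-dioxolan-2-yl}prop-2-en-1-ol | OC/C(C)=C\C1(C/C=C/C=C(C)/CC/C=C(C)/CC/C=C(C)/CCC=C(C)C)OCCO1 | intermediate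
14 | (2Z)-2-methyl-3-{2-[(2E,4E,8E,12E)-5,9,13,17-tetramethyloctadeca-2,4,8,12,16-pentaen-1-yl]-1,3-dioxolan-2-yl}prop-2-enal | O=C/C(C)=C\C1(C/C=C/C=C(C)/CC/C=C(C)/CC/C=C(C)/CCC=C(C)C)OCCO1 | intermediate
15 | (8S,9S)-7-methyl-9-[(2E,6E,10E)-3,7,11,15-tetramethylhexadeca-2,6,10,14-tetraen-1-yl]-1,4-dioxaspiro[4.5]dec-6-en-8-ol | CC(C)=CCC/C(C)=C/CC/C(C)=C/CC/C(C)=C/C[C@H]1CC2(OCCO2)C=C(C)[C@H]1O | intermediate
16 | (4S,5S)-4-hydroxy-3-methyl-5-[(2E,6E,10E)-3,7,11,15-tetramethylhexadeca-2,6,10,14-tetraen-1-yl]cyclohex-2-en-1-one | CC(C)=CCC/C(C)=C/CC/C(C)=C/CC/C(C)=C/C[C@H]1CC(=O)C=C(C)[C@H]1O | target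

**Step count and risks**

Total step count: 12. Longest linear sequence: 10 steps (1 → 2 → 4 → 5 → 10 → 11 → 12 → 13 → 14 → 15 → 16).

Steps most likely to fail:

Step 11. The chiral ligand may discriminate poorly between the two cis-fused modes of oxidative cyclisation (low enantiomeric purity), and the tether may not enforce the cis-fused arrangement as strongly as argued (trans isomer formed alongside). The fallback removes both demands from the nickel step and sets C4 by a reagent-controlled reduction instead. It sets out from 14: cyclisation with the ligand-free catalyst (Ni(acac)2, Et3B, THF) should give the cyclised alcohol as a stereoisomer mixture F1. Dess–Martin oxidation of F1 gives the racemic spiro-ketal enone F2, in which only C9 is stereogenic. Reduction of F2 with the (R)-Me-CBS oxazaborolidine and catecholborane (toluene, −78 °C; CBS reduction of an α-substituted cyclohexenone, the alkenyl side acting as the large group) should deliver hydride to one face of the carbonyl in both enantiomers. This gives the cis alcohol 15 from the (9S) half and the trans alcohol F3 from the (9R) half, two diastereomers that are separated by chromatography. The route is rejoined at 15.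

Step 6. The ring-opened β-ketal aldehyde may lose a ketal oxygen by β-elimination under the basic ylide conditions, and stereomutation of the allylic ylide may erode the E selectivity at the new bond and the geometry at C2'=C3'. The fallback reverses the polarity of the olefination so that the geranylgeranyl unit enters as an enal with its double bonds untouched. It sets out from lactone 4 and alcohol 6: LiAlH4 reduction of 4 gives the diol F4. Mitsunobu thioetherification with 1-phenyl-1H-tetrazole-5-thiol (PPh3, DIAD) should take place only at the unhindered CH2CH2OH (the neopentyl-type CH2OH beside the ketal is slow in SN2) and give the sulfide F5. Oxidation with H2O2 and (NH4)6Mo7O24 gives the sulfone F6. MnO2 oxidation of 6 gives geranylgeranial F7. Julia–Kocienski olefination of F6 with F7 (KN(SiMe3)2, 2.1 equiv, THF, −78 °C) should give mainly the E-diene and rejoins the route at 10.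

Step 10. The Z-hydroxy ketal 13 may cyclise to a furan on traces of acid before it is oxidised, and the Z-enal may isomerise to the E-enal on the oxidant surface; the E-isomer cannot close the ring. The fallback builds the Z-enal without the allylic alcohol and without an oxidation. It sets out from aldehyde 11: Corey–Fuchs dibromo-olefination (CBr4, PPh3, Zn, CH2Cl2) gives the 1,1-dibromoalkene F8. A trans-selective Negishi monomethylation (MeZnCl, PdCl2(DPEphos), THF) replaces the bromine trans to the ketal carbon and gives the (Z)-bromoalkene F9. Bromine–lithium exchange (t-BuLi, Et2O, −78 °C) and formylation with DMF, both with retention at the alkene, give the enal cold and rejoin the route at 14.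

**Further compounds**

F1 | step 11 | 7-methyl-9-[(2E,6E,10E)-3,7,11,15-tetramethylhexadeca-2,6,10,14-tetraen-1-yl]-1,4-dioxaspiro[4.5]dec-6-en-8-ol, racemic mixture of cis and trans isomers | CC(C)=CCC/C(C)=C/CC/C(C)=C/CC/C(C)=C/CC1CC2(OCCO2)C=C(C)C1O
F2 | step 11 | racemic 7-methyl-9-[(2E,6E,10E)-3,7,11,15-tetramethylhexadeca-2,6,10,14-tetraen-1-yl]-1,4-dioxaspiro[4.5]dec-6-en-8-one | CC(C)=CCC/C(C)=C/CC/C(C)=C/CC/C(C)=C/CC1CC2(OCCO2)C=C(C)C1=O
F3 | step 11 | (8S,9R)-7-methyl-9-[(2E,6E,10E)-3,7,11,15-tetramethylhexadeca-2,6,10,14-tetraen-1-yl]-1,4-dioxaspiro[4.5]dec-6-en-8-ol (trans isomer) | CC(C)=CCC/C(C)=C/CC/C(C)=C/CC/C(C)=C/C[C@@H]1CC2(OCCO2)C=C(C)[C@H]1O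
F4 | step 6 | [2-(2-hydroxyethyl)-1,3-dioxolan-2-yl]methanol | OCCC1(CO)OCCO1
F5 | step 6 | (2-{2-[(1-phenyl-1H-tetrazol-5-yl)sulfanyl]ethyl}-1,3-dioxolan-2-yl)methanol | OCC1(CCSc2nnnn2-c2ccccc2)OCCO1
F6 | step 6 | (2-{2-[(1-phenyl-1H-tetrazol-5-yl)sulfonyl]ethyl}-1,3-dioxolan-2-yl)methanol | OCC1(CCS(=O)(=O)c2nnnn2-c2ccccc2)OCCO1
F7 | step 6 | (2E,6E,10E)-3,7,11,15-tetramethylhexadeca-2,6,10,14-tetraenal (geranylgeranial) | CC(C)=CCC/C(C)=C/CC/C(C)=C/CC/C(C)=C/C=O
F8 | step 10 | 2-(2,2-dibromoethenyl)-2-[(2E,4E,8E,12E)-5,9,13,17-tetramethyloctadeca-2,4,8,12,16-pentaen-1-yl]-1,3-dioxolane | BrC(Br)=CC1(C/C=C/C=C(C)/CC/C=C(C)/CC/C=C(C)/CCC=C(C)C)OCCO1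
F9 | step 10 | 2-[(1Z)-2-bromoprop-1-en-1-yl]-2-[(2E,4E,8E,12E)-5,9,13,17-tetramethyloctadeca-2,4,8,12,16-pentaen-1-yl]-1,3-dioxolane | Br/C(C)=C\C1(C/C=C/C=C(C)/CC/C=C(C)/CC/C=C(C)/CCC=C(C)C)OCCO1
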